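**Assumption (one line):** germacrane numbering is used throughout (C12 = lactone carbonyl, ring O on C6, C7 carries C11, C8 = angelate carbon, C9 = ketone, C10 = CHMe, C4 = tertiary carbinol, C5 = isobutyrate carbon); compounds 5, 11, 20 and the chiral reagents are taken as purchasable.

## Retrosynthetic overview

1. Target ⇐ C8 angeloylation and C5 isobutyrylation of a 4,5-diol that comes from C4-selective hydrolysis of a (4R,5R)-oxirane.
2. The ten-membered carbocycle and the α-methylene-γ-lactone are closed together through the C6–C7 bond. A 2-(methoxycarbonyl)allyl chromium species, an ester homoenolate (β-acyl carbanion) equivalent, adds to the C6 aldehyde. C7 (the acrylate β-carbon) and C6 (the aldehyde carbon) are both natural acceptor carbons.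
3. The open-chain precursor ⇐ cross-metathesis (C7=C11), Sharpless epoxidation (C4, C5), Brown γ-alkoxyallylboration (C8–C9 bond, C8 stereocentre), Ru–BINAP hydrogenation (C10).
4. C1–C6, C9, C10, C14 and C15 all come from geranyl acetate.
5. Ring order: oxirane (step 5), then carbocycle and lactone in one operation (step 8), then the oxirane is opened (step 9).

## Route

Step 1
Reactants: 1 geranyl acetate
Product: 2 (2E,6E)-8-hydroxy-3,7-dimethylocta-2,6-dien-1-yl acetate
Conditions: SeO2 (0.2 equiv), t-BuOOH (3 equiv), salicylic acid (0.1 equiv), CH2Cl2, rt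
Reagents that add atoms: tert-butyl hydroperoxide, CC(C)(C)OO (oxygen relayed through SeO2, O=[Se]=O)
Why: SeO2/t-BuOOH allylic oxidation (ene reaction then 2,3-sigmatropic shift) attacks only the (E)-methyl group of the electron-rich terminal alkene and leaves the deactivated allylic-acetate alkene alone; no stereocentre is formed.

Step 2
Reactants: 2 (2E,6E)-8-hydroxy-3,7-dimethylocta-2,6-dien-1-yl acetate
Product: 3 (2E,7R)-8-hydroxy-3,7-dimethyloct-2-en-1-yl acetate
Conditions: Ru(OAc)2[(R)-BINAP] (1 mol %), H2 (50 atm), MeOH, rt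
Reagents that add atoms: none
Why: Noyori hydroxyl-directed asymmetric hydrogenation reduces only the alkene of the free allylic alcohol (the acetate-bearing alkene cannot bind Ru through OH) and sets C10 as R under catalyst control; the (R)-ligand is assigned from the geraniol quadrant mnemonic, and the antipodal ligand is the remedy if the sense proves opposite.

Step 3
Reactants: 3 (2E,7R)-8-hydroxy-3,7-dimethyloct-2-en-1-yl acetate
Product: 4 (2E,7R)-3,7-dimethyl-8-oxooct-2-en-1-yl acetate
Conditions: Dess–Martin periodinane, NaHCO3, CH2Cl2, 0 °C → rt; used crude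
Reagents that add atoms: none
Why: Buffered Dess–Martin oxidation gives the α-methyl aldehyde without epimerising C10, and the aldehyde is taken on at once.

Step 4
Reactants: 4 (2E,7R)-3,7-dimethyl-8-oxooct-2-en-1-yl acetate; 5 allyl methoxymethyl ether
Product: 9 (2E,7R,8R,9R)-9-(methoxymethoxy)-3,7-dimethylundeca-2,10-diene-1,8-diol, via lithiated allyl ether 6 (not isolated), via allylborane 7 (not isolated), via acetate adduct 8 (not isolated)
Conditions: 5, s-BuLi, THF, −78 °C; (−)-Ipc2BOMe; BF3·OEt2; 4, −78 °C → rt; then 3 M NaOH, 30% H2O2, MeOH, rt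
Reagents that add atoms: none
Why: Brown asymmetric γ-alkoxyallylboration: the (Z)-γ-alkoxyallylborane (an α-alkoxy carbanion equivalent) adds through a chair transition state to the Si face of the aldehyde under Ipc control, giving the syn (8R,9R) mono-MOM diol, so germacrane C8 is set by the reagent, and the alkaline peroxide work-up cleaves both the B–O bond and the acetate.

Step 5
Reactants: 9 (2E,7R,8R,9R)-9-(methoxymethoxy)-3,7-dimethylundeca-2,10-diene-1,8-diol
Product: 10 (2R,3R,7R,8R,9R)-2,3-epoxy-9-(methoxymethoxy)-3,7-dimethylundec-10-ene-1,8-diol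
Conditions: Ti(OiPr)4 (0.2 equiv), D-(−)-diethyl tartrate (0.25 equiv), t-BuOOH (2 equiv), 4 Å molecular sieves, CH2Cl2, −20 °C
Reagents that add atoms: tert-butyl hydroperoxide, CC(C)(C)OO
Why: Katsuki–Sharpless asymmetric epoxidation of the (E)-allylic alcohol with the D-tartrate gives the (2R,3R)-oxirane (germacrane 4R,5R) by reagent control, while the monosubstituted alkene next to a homoallylic hydroxyl is not epoxidised.

Step 6
Reactants: 10 (2R,3R,7R,8R,9R)-2,3-epoxy-9-(methoxymethoxy)-3,7-dimethylundec-10-ene-1,8-diol; 11 methyl 2-(bromomethyl)acrylate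
Product: 12 methyl (2Z,4R,5R,6R,10R,11R)-2-(bromomethyl)-10,11-epoxy-5,12-dihydroxy-4-(methoxymethoxy)-6,10-dimethyldodec-2-enoate
Conditions: 11 (10 equiv), RuCl2(H2IMes)(=CH-2-iPrOC6H4) (second-generation Hoveyda–Grubbs catalyst, 10 mol %), CH2Cl2, 40 °C
Reagents that add atoms: none
Why: Olefin cross-metathesis of the only monosubstituted alkene with a 1,1-disubstituted acrylate that does not homodimerise gives the more stable trisubstituted enoate with the chain trans to the ester (Z by CIP); no stereocentre is touched.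

Step 7
Reactants: 12 methyl (2Z,4R,5R,6R,10R,11R)-2-(bromomethyl)-10,11-epoxy-5,12-dihydroxy-4-(methoxymethoxy)-6,10-dimethyldodec-2-enoate
Product: 13 methyl (2Z,4R,6R,10R,11S)-2-(bromomethyl)-10,11-epoxy-4-(methoxymethoxy)-6,10-dimethyl-5,12-dioxododec-2-enoate
Conditions: Dess–Martin periodinane (3 equiv), NaHCO3, CH2Cl2, 0 °C → rt; used at once
Reagents that add atoms: none
Why: One buffered Dess–Martin oxidation converts the epoxy alcohol into the epoxy aldehyde and the secondary alcohol into the C9 ketone under neutral conditions that spare the allylic bromide and the acidic C8 and C10 hydrogens (the 11S label is a CIP priority change only).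

Step 8
Reactants: 13 methyl (2Z,4R,6R,10R,11S)-2-(bromomethyl)-10,11-epoxy-4-(methoxymethoxy)-6,10-dimethyl-5,12-dioxododec-2-enoate
Product: 16 (4R,5R,6S,7S,8R,10R)-4,5-epoxy-8-(methoxymethoxy)-9-oxogermacr-11(13)-en-12,6-olide, via allylchromium dichloride 14 (not isolated), via hydroxy ester 15 (not isolated)
Conditions: CrCl2 (8 equiv), THF (2 mM, syringe-pump addition of 13 over 12 h), rt; aq NH4Cl
Reagents that add atoms: none
Why: Intramolecular Nozaki–Hiyama (chromium Barbier) allylation: divalent chromium turns the bromide into a 2-(methoxycarbonyl)allyl derivative of trivalent chromium that reacts through C7 (the β-carbon of the ester, an acceptor carbon in 13) as an ester homoenolate equivalent with the C6 aldehyde; a chair transition state with the tether carbons C5 and C8 both equatorial gives the 6,7-anti adduct and hence the trans-lactone after the alkoxide closes on the ester, H-8 lies in the allyl plane (1,3-allylic strain) so the aldehyde arrives on the tether face anti to OMOM, and the (4R,5R)-oxirane enforces the 6S,7S sense in the way known for chromium closures of epoxy-aldehyde precursors of parthenolide-type germacranolides.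

Step 9
Reactants: 16 (4R,5R,6S,7S,8R,10R)-4,5-epoxy-8-(methoxymethoxy)-9-oxogermacr-11(13)-en-12,6-olide
Product: 17 (4S,5R,6S,7S,8R,10R)-4,5-dihydroxy-8-(methoxymethoxy)-9-oxogermacr-11(13)-en-12,6-olide
Conditions: HClO4 (5% aq, cat.), THF/H2O 3:1, 0 °C → rt
Reagents that add atoms: water, O
Why: Acid-catalysed epoxide hydrolysis: water opens the protonated oxirane at the tertiary C4 with inversion (C5 is secondary and deactivated by the neighbouring lactone oxygen), so C4 becomes S and the C5–O bond is retained; the MOM ether survives dilute aqueous acid.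

Step 10
Reactants: 17 (4S,5R,6S,7S,8R,10R)-4,5-dihydroxy-8-(methoxymethoxy)-9-oxogermacr-11(13)-en-12,6-olide
Product: 18 (4S,5R,6S,7S,8R,10R)-4-hydroxy-5-isobutyryloxy-8-(methoxymethoxy)-9-oxogermacr-11(13)-en-12,6-olide
Conditions: isobutyric anhydride (3 equiv), Et3N, DMAP (cat.), CH2Cl2, 0 °C → rt
Reagents that add atoms: isobutyric anhydride, CC(C)C(=O)OC(=O)C(C)C
Why: DMAP-catalysed acylation takes the only secondary hydroxyl (C5), the tertiary C4 hydroxyl being inert under these mild conditions, which also do not epimerise C8 or C10.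

Step 11
Reactants: 18 (4S,5R,6S,7S,8R,10R)-4-hydroxy-5-isobutyryloxy-8-(methoxymethoxy)-9-oxogermacr-11(13)-en-12,6-olide
Product: 19 (4S,5R,6S,7R,8R,10R)-4,8-dihydroxy-5-isobutyryloxy-9-oxogermacr-11(13)-en-12,6-olide
Conditions: Me2BBr (3 equiv), CH2Cl2, −78 °C; then aq NaHCO3/THF
Reagents that add atoms: none
Why: Lewis-acid acetal cleavage with Me2BBr removes the MOM ether at −78 °C without touching the esters, the lactone or the tertiary alcohol (the 7R label is a CIP priority change only; no centre is altered).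

Step 12
Reactants: 19 (4S,5R,6S,7R,8R,10R)-4,8-dihydroxy-5-isobutyryloxy-9-oxogermacr-11(13)-en-12,6-olide; 20 angelic acid
Product: 22 CNP0141258.2 [(4S,5R,6S,7S,8R,10R)-8-angeloyloxy-4-hydroxy-5-isobutyryloxy-9-oxogermacr-11(13)-en-12,6-olide], via mixed anhydride 21 (not isolated)
Conditions: 20 (5 equiv), 2,4,6-trichlorobenzoyl chloride (5 equiv), Et3N (6 equiv), toluene, rt, 2 h; then 19, 75 °C
Reagents that add atoms: none
Why: Yamaguchi mixed-anhydride esterification run without DMAP, the protocol that keeps the (Z) geometry of angelates, acylates the secondary C8 hydroxyl at the less hindered angeloyl carbonyl while the tertiary C4 hydroxyl stays free.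

## Compound list

1 | geranyl acetate | CC(C)=CCC/C(C)=C/COC(C)=O | starting material
2 | (2E,6E)-8-hydroxy-3,7-dimethylocta-2,6-dien-1-yl acetate | OC/C(C)=C/CC/C(C)=C/COC(C)=O | intermediate
3 | (2E,7R)-8-hydroxy-3,7-dimethyloct-2-en-1-yl acetate | OC[C@H](C)CCC/C(C)=C/COC(C)=O | intermediate
4 | (2E,7R)-3,7-dimethyl-8-oxooct-2-en-1-yl acetate | O=C[C@H](C)CCC/C(C)=C/COC(C)=O | intermediate
5 | allyl methoxymethyl ether [3-(methoxymethoxy)prop-1-ene] | C=CCOCOC | starting material
6 | (Z)-3-(methoxymethoxy)allyllithium | [Li]C/C=C\OCOC | intermediate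
7 | B-[(Z)-3-(methoxymethoxy)allyl]diisopinocampheylborane (Ipc groups from (+)-α-pinene) | COCO/C=C\CB([C@@H]1C[C@@H]2C[C@H]([C@H]1C)C2(C)C)[C@@H]1C[C@@H]2C[C@H]([C@H]1C)C2(C)C | intermediate
8 | (2E,7R,8R,9R)-8-hydroxy-9-(methoxymethoxy)-3,7-dimethylundeca-2,10-dien-1-yl acetate | C=C[C@@H](OCOC)[C@H](O)[C@H](C)CCC/C(C)=C/COC(C)=O | intermediate
9 | (2E,7R,8R,9R)-9-(methoxymethoxy)-3,7-dimethylundeca-2,10-diene-1,8-diol | C=C[C@@H](OCOC)[C@H](O)[C@H](C)CCC/C(C)=C/CO | intermediate
10 | (2R,3R,7R,8R,9R)-2,3-epoxy-9-(methoxymethoxy)-3,7-dimethylundec-10-ene-1,8-diol | C=C[C@@H](OCOC)[C@H](O)[C@H](C)CCC[C@@]1(C)O[C@@H]1CO | intermediate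
11 | methyl 2-(bromomethyl)acrylate | C=C(CBr)C(=O)OC | starting material
12 | methyl (2Z,4R,5R,6R,10R,11R)-2-(bromomethyl)-10,11-epoxy-5,12-dihydroxy-4-(methoxymethoxy)-6,10-dimethyldodec-2-enoate | COC(=O)/C(CBr)=C/[C@@H](OCOC)[C@H](O)[C@H](C)CCC[C@@]1(C)O[C@@H]1CO | intermediate
13 | methyl (2Z,4R,6R,10R,11S)-2-(bromomethyl)-10,11-epoxy-4-(methoxymethoxy)-6,10-dimethyl-5,12-dioxododec-2-enoate | COC(=O)/C(CBr)=C/[C@@H](OCOC)C(=O)[C@H](C)CCC[C@@]1(C)O[C@@H]1C=O | intermediate
14 | allylchromium dichloride derived from 13 (CrCl2 unit in place of Br) | COC(=O)/C(C[Cr](Cl)Cl)=C/[C@@H](OCOC)C(=O)[C@H](C)CCC[C@@]1(C)O[C@@H]1C=O | intermediate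
15 | methyl (4R,5R,6S,7S,8R,10R)-4,5-epoxy-6-hydroxy-8-(methoxymethoxy)-9-oxogermacr-11(13)-en-12-oate (ten-membered hydroxy ester, formed as its chromium alkoxide) | C=C(C(=O)OC)[C@@H]1[C@@H](OCOC)C(=O)[C@H](C)CCC[C@@]2(C)O[C@@H]2[C@H]1O | intermediate
16 | (4R,5R,6S,7S,8R,10R)-4,5-epoxy-8-(methoxymethoxy)-9-oxogermacr-11(13)-en-12,6-olide | C=C1C(=O)O[C@H]2[C@H]1[C@@H](OCOC)C(=O)[C@H](C)CCC[C@@]3(C)O[C@@H]32 | intermediate
17 | (4S,5R,6S,7S,8R,10R)-4,5-dihydroxy-8-(methoxymethoxy)-9-oxogermacr-11(13)-en-12,6-olide | C=C1C(=O)O[C@H]2[C@H]1[C@@H](OCOC)C(=O)[C@H](C)CCC[C@](C)(O)[C@@H]2O | intermediate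
18 | (4S,5R,6S,7S,8R,10R)-4-hydroxy-5-isobutyryloxy-8-(methoxymethoxy)-9-oxogermacr-11(13)-en-12,6-olide | C=C1C(=O)O[C@H]2[C@H]1[C@@H](OCOC)C(=O)[C@H](C)CCC[C@](C)(O)[C@@H]2OC(=O)C(C)C | intermediate
19 | (4S,5R,6S,7R,8R,10R)-4,8-dihydroxy-5-isobutyryloxy-9-oxogermacr-11(13)-en-12,6-olide | C=C1C(=O)O[C@H]2[C@H]1[C@@H](O)C(=O)[C@H](C)CCC[C@](C)(O)[C@@H]2OC(=O)C(C)C | intermediate
20 | angelic acid [(Z)-2-methylbut-2-enoic acid] | C/C=C(/C)C(=O)O | starting material
21 | angelic 2,4,6-trichlorobenzoic anhydride | C/C=C(/C)C(=O)OC(=O)c1c(Cl)cc(Cl)cc1Cl | intermediate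
22 | CNP0141258.2, (4S,5R,6S,7S,8R,10R)-8-angeloyloxy-4-hydroxy-5-isobutyryloxy-9-oxogermacr-11(13)-en-12,6-olide | C=C1C(=O)O[C@H]2[C@H]1[C@@H](OC(=O)/C(C)=C\C)C(=O)[C@H](C)CCC[C@](C)(O)[C@@H]2OC(=O)C(C)C | target

## Step count and risks

Total: 12 steps. Longest linear sequence: 12 steps (1 → 22); all other partners are bought.

**Step 8 (ring closure).** A ten-membered ring is closed against oligomerisation. The 6S,7S sense rests on macrocyclic control, and the allylchromium could lose the C8 alkoxy group by β-elimination. The fallback sets out from bromide 12. (Bu3Sn)2 with Pd(PPh3)4 exchanges bromine for tin to give the allylstannane diol F1, and Dess–Martin oxidation gives the stannyl keto epoxy-aldehyde F2. MgBr2·OEt2 (CH2Cl2, −78 °C, 1 mM) then closes the ring by a Lewis-acid-driven allylstannane addition through an open transition state in which magnesium bridges the aldehyde and oxirane oxygens. This chelation control gives the required 5,6-threo relationship without a reductant. Hydroxy ester 15 lactonises and the route is rejoined at 16.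

**Step 6 (cross-metathesis).** The alkene carries an allylic ether and the partner is a hindered, electron-poor 1,1-disubstituted acrylate, so conversion may be low. The fallback sets out from 10 and builds the trisubstituted acrylate by olefination instead. Ozonolysis (O3, CH2Cl2/MeOH, −78 °C; PPh3) gives the aldehyde F3. Wittig reaction with methyl 3-(tert-butyldimethylsilyloxy)-2-(triphenylphosphoranylidene)propanoate (toluene, 60 °C) gives the silyl ether enoate F4. Dess–Martin oxidation of both hydroxyls gives the keto epoxy-aldehyde F5, HF·pyridine frees the allylic alcohol F6, and PPh3/NBS (CH2Cl2, −20 °C) gives the bromide, rejoining the route at 13.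

**Step 9 (oxirane hydrolysis inside the ring).** Elimination to an allylic alcohol or transannular capture by the C9 carbonyl could compete with clean inversion at C4. The fallback sets out from 10 and fixes the diol on the open chain before ring closure. Acetone with BF3·OEt2 (cat., −20 °C) converts the oxirane into the acetonide F7 with inversion at C4. Cross-metathesis with 11 as in step 6 gives the bromide F8, Dess–Martin oxidation gives the keto aldehyde F9, and CrCl2 closure as in step 8 gives the macrocyclic acetonide lactone F10. Aqueous AcOH (60 °C) releases the diol and the route is rejoined at 17.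

## Further compounds

F1 | step 8 | methyl (2Z,4R,5R,6R,10R,11R)-10,11-epoxy-5,12-dihydroxy-4-(methoxymethoxy)-6,10-dimethyl-2-[(tributylstannyl)methyl]dodec-2-enoate | COC(=O)/C(C[Sn](CCCC)(CCCC)CCCC)=C/[C@@H](OCOC)[C@H](O)[C@H](C)CCC[C@@]1(C)O[C@@H]1CO
F2 | step 8 | methyl (2Z,4R,6R,10R,11S)-10,11-epoxy-4-(methoxymethoxy)-6,10-dimethyl-5,12-dioxo-2-[(tributylstannyl)methyl]dodec-2-enoate | COC(=O)/C(C[Sn](CCCC)(CCCC)CCCC)=C/[C@@H](OCOC)C(=O)[C@H](C)CCC[C@@]1(C)O[C@@H]1C=O
F3 | step 6 | (2S,3R,4R,8R,9R)-8,9-epoxy-3,10-dihydroxy-2-(methoxymethoxy)-4,8-dimethyldecanal | O=C[C@@H](OCOC)[C@H](O)[C@H](C)CCC[C@@]1(C)O[C@@H]1CO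
F4 | step 6 | methyl (2E,4R,5R,6R,10R,11R)-2-{[(tert-butyldimethylsilyl)oxy]methyl}-10,11-epoxy-5,12-dihydroxy-4-(methoxymethoxy)-6,10-dimethyldodec-2-enoate | COC(=O)/C(CO[Si](C)(C)C(C)(C)C)=C/[C@@H](OCOC)[C@H](O)[C@H](C)CCC[C@@]1(C)O[C@@H]1CO
F5 | step 6 | methyl (2E,4R,6R,10R,11S)-2-{[(tert-butyldimethylsilyl)oxy]methyl}-10,11-epoxy-4-(methoxymethoxy)-6,10-dimethyl-5,12-dioxododec-2-enoate | COC(=O)/C(CO[Si](C)(C)C(C)(C)C)=C/[C@@H](OCOC)C(=O)[C@H](C)CCC[C@@]1(C)O[C@@H]1C=O
F6 | step 6 | methyl (2E,4R,6R,10R,11S)-10,11-epoxy-2-(hydroxymethyl)-4-(methoxymethoxy)-6,10-dimethyl-5,12-dioxododec-2-enoate | COC(=O)/C(CO)=C/[C@@H](OCOC)C(=O)[C@H](C)CCC[C@@]1(C)O[C@@H]1C=O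
F7 | step 9 | [(4R,5S)-5-[(4R,5R,6R)-5-hydroxy-6-(methoxymethoxy)-4-methyloct-7-en-1-yl]-2,2,5-trimethyl-1,3-dioxolan-4-yl]methanol | C=C[C@@H](OCOC)[C@H](O)[C@H](C)CCC[C@]1(C)OC(C)(C)O[C@@H]1CO
F8 | step 9 | methyl (2Z,4R,5R,6R)-2-(bromomethyl)-5-hydroxy-9-[(4S,5R)-5-(hydroxymethyl)-2,2,4-trimethyl-1,3-dioxolan-4-yl]-4-(methoxymethoxy)-6-methylnon-2-enoate | COC(=O)/C(CBr)=C/[C@@H](OCOC)[C@H](O)[C@H](C)CCC[C@]1(C)OC(C)(C)O[C@@H]1CO
F9 | step 9 | methyl (2Z,4R,6R)-2-(bromomethyl)-9-[(4S,5S)-5-formyl-2,2,4-trimethyl-1,3-dioxolan-4-yl]-4-(methoxymethoxy)-6-methyl-5-oxonon-2-enoate | COC(=O)/C(CBr)=C/[C@@H](OCOC)C(=O)[C@H](C)CCC[C@]1(C)OC(C)(C)O[C@@H]1C=O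
F10 | step 9 | (4S,5R,6S,7S,8R,10R)-4,5-(isopropylidenedioxy)-8-(methoxymethoxy)-9-oxogermacr-11(13)-en-12,6-olide | C=C1C(=O)O[C@H]2[C@H]1[C@@H](OCOC)C(=O)[C@H](C)CCC[C@]3(C)OC(C)(C)O[C@H]23
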